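**Retrosynthetic overview**
- Target 28 ⇐ 1‑O‑acetylation and global desilylation of a tetracyclic enone; ring D (C13–C16) with the C15–C16(=C17) unit ⇐ tin‑hydride radical cyclisation of a C8 propargylic alcohol (C8 aldehyde + acetylene) onto the C12=C13 alkene.
- Ring C (C9–C11 and C8–C14, cis O11/O14) ⇐ Diels–Alder reaction of a 3‑formyl‑5,6‑dihydropyran‑2‑one (C8=C9 of the spiro δ‑lactone) with (1E,3E)‑1,4‑bis(silyloxy)butadiene.
- Spiro δ‑lactone (C20–O–C7) ⇐ hydride reduction and oxidative lactonisation of the key‑step product; ring A ⇐ C4–C5 and C1–C10 formed together by an iron‑hydride radical–polar crossover (4+2) annulation of 4‑methylpent‑4‑enal with an α‑substituted (5R)‑5‑menthyloxybutenolide.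
- Enabling feature: C6 (on C5) and C20 (on C10) are oxygenated one‑carbon arms that are cis on ring A, so the C5–C10 bond can be the former C=C of a butenolide whose carbonyl is C20 and whose acetal carbon is C6 (auxiliary site); C4 is a gem‑dimethyl carbon (tertiary radical from an isopropenyl group) and C1 a carbinol next to quaternary C10 (aldol of the lactone enolate).
- Ring order: butenolide (temporary ring, opened in step 5) → ring A → δ‑lactone → ring C → ring D.

Key step: step 3

Remark: atoms are numbered as in ent‑kaurane (ring A = C1–C5/C10; C6 and C20 = CH2O arms on C5 and C10; δ‑lactone = C20–O–C7–C8–C9–C10; ring C = C8/C9/C11–C14; ring D = C8/C14/C13/C16/C15; C17 = exocyclic CH2; α/β as in the usual drawing); compounds 1, 4, 6 and 18 are taken as commercially available.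

**Step 1**
Reactants: 1 (5R)-5-[(1R,2S,5R)-menthyloxy]furan-2(5H)-one
Product: 3 (5R)-3-bromo-5-(l-menthyloxy)furan-2(5H)-one, via trans-3,4-dibromolactone 2 (not isolated)
Conditions: Br2, CH2Cl2, 0 °C; then pyridine, 0 °C → rt
Reagents that add atoms: bromine, BrBr
Why: Bromine adds across the butenolide alkene and pyridine‑induced dehydrobromination (α‑deprotonation, loss of the β‑bromide) should restore conjugation as the α‑bromobutenolide without touching the acetal stereocentre (bromination–dehydrobromination).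

**Step 2**
Reactants: 3 (5R)-3-bromo-5-(l-menthyloxy)furan-2(5H)-one; 4 (3-ethoxy-3-oxopropyl)zinc bromide
Product: 5 ethyl 3-[(5R)-5-(l-menthyloxy)-2-oxo-2,5-dihydrofuran-3-yl]propanoate
Conditions: Pd(PPh3)4 (5 mol %), THF, rt → 45 °C
Reagents that add atoms: none
Why: Negishi coupling (oxidative addition of zerovalent palladium into the α‑bromoenoate C–Br bond, transmetallation with the zinc homoenolate, reductive elimination) should attach the C9–C8–C7 chain to C10 under neutral conditions that leave the base‑sensitive acetal centre intact.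

**Step 3**
Reactants: 5 ethyl 3-[(5R)-5-(l-menthyloxy)-2-oxo-2,5-dihydrofuran-3-yl]propanoate; 6 4-methylpent-4-enal
Product: 8 cis-fused ring A hydroxy lactone (1-OH cis to the lactone carbonyl C20; menthyloxy anti to C4), via iron lactone enolate 7 (not isolated)
Conditions: Fe(acac)3 (0.3 equiv), PhSiH2(Oi-Pr) (2.5 equiv), THF, 0 °C → rt, slow addition of 6 (1.5 equiv); aq. NH4F work-up
Reagents that add atoms: none
Why: Proposed new method: the iron hydride formed from Fe(acac)3 and the silane should transfer a hydrogen atom to the 1,1‑disubstituted alkene of 6 (Markovnikov), the tertiary C4 radical adds to the butenolide β‑carbon C5 of 5 (Giese addition), and the C10 α‑lactone radical is reduced by divalent iron to the trivalent‑iron lactone enolate 7, which adds to the tethered aldehyde C1. The closest known reaction type is the hydrogen‑atom‑transfer‑initiated radical–polar crossover annulation of γ,δ‑unsaturated aldehydes with cyclic enones, together with the iron‑hydride Giese coupling of alkenes with butenolides; the new element is a lactone in place of a ketone as the enolate precursor. Ring A (C1–C5, C10) is closed by a 6‑(enolexo)‑exo‑trig aldol after the intermolecular C4–C5 bond formation, so the step is a formal (4+2) annulation forming C4–C5 and C1–C10. C5 is set by radical attack anti to the menthyloxy group on the adjacent acetal carbon C6, C10 follows because the four‑carbon tether on C5 can only reach the same face of the planar enolate (cis‑fused 5/6 system), and C1 is set by a closed, metal‑chelated chair transition state that keeps the aldehyde oxygen next to the enolate oxygen, placing the new hydroxyl cis to C20. The step needs hydrogen‑atom transfer to the electron‑rich alkene of 6 rather than to the electron‑poor trisubstituted alkene of 5 (secured by the polarity of the iron hydride), aldol trapping faster than protonation of the enolate (favoured by the aprotic medium and the intramolecular six‑membered closure) and anti‑facial attack (secured by the acetal stereocentre next to C5).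

**Step 4**
Reactants: 8 cis-fused ring A hydroxy lactone
Product: 9 1-O-triethylsilyl ether of 8
Conditions: TESOTf, 2,6-lutidine, CH2Cl2, −78 → 0 °C
Reagents that add atoms: triethylsilyl trifluoromethanesulfonate, CC[Si](CC)(CC)OS(=O)(=O)C(F)(F)F
Why: Silylation of the hindered secondary alcohol with the silyl triflate (no stereocentre changes) should block O1 so that it cannot compete with O20 for the C7 carbonyl in step 6 and survives the hydride and enolate steps.

**Step 5**
Reactants: 9 1-O-triethylsilyl ether of 8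
Product: 10 triol (CH2OH at C6, C20 and C7; 1α-OTES)
Conditions: LiAlH4, THF, 0 °C; Rochelle-salt work-up
Reagents that add atoms: none
Why: Hydride reduction of the pseudo‑ester (C20 carbonyl to CH2OH, released C6 aldehyde to CH2OH with loss of menthol) and of the ethyl ester should give the triol, erasing the auxiliary centre C6 and leaving C1, C5 and C10 untouched.

**Step 6**
Reactants: 10 triol
Product: 12 spiro δ-lactone (7,20-olide) with free 6-OH and 1α-OTES, via lactol 11 (not isolated)
Conditions: TEMPO (0.2 equiv), PhI(OAc)2 (2.5 equiv), CH2Cl2, rt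
Reagents that add atoms: none
Why: TEMPO/PhI(OAc)2 oxidative lactonisation: the oxoammonium species should oxidise the only unhindered primary alcohol (C7) much faster than the two neopentyl ones, the aldehyde is captured by O20 as the six‑membered lactol (O6 could only give a seven‑membered ring), and the lactol is oxidised on to the δ‑lactone.

**Step 7**
Reactants: 12 spiro δ-lactone with free 6-OH
Product: 13 6-O-TBDPS spiro δ-lactone
Conditions: TBDPSCl, imidazole, DMAP (cat.), DMF, rt → 40 °C
Reagents that add atoms: tert-butyl(chloro)diphenylsilane, CC(C)(C)[Si](Cl)(c1ccccc1)c1ccccc1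
Why: Silylation of the remaining primary alcohol with a group that is stable to the later selective removal of the triethylsilyl ether; no stereocentre is affected.

**Step 8**
Reactants: 13 6-O-TBDPS spiro δ-lactone
Product: 15 8-formyl δ-lactone (hydroxymethylene tautomer in equilibrium; C8 epimers), via lithium lactone enolate 14 (not isolated)
Conditions: LDA (1.2 equiv), THF, −78 °C; then HCO2Et, −78 → 0 °C; aq. NH4Cl
Reagents that add atoms: ethyl formate, CCOC=O
Why: Claisen formylation of the lactone lithium enolate (C8 is the only acidic position) should introduce C15 and make C8–H 1,3‑dicarbonyl‑acidic for the next step.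

**Step 9**
Reactants: 15 8-formyl δ-lactone
Product: 17 3-formyl-5,6-dihydropyran-2-one (C8=C9) spiro-fused to ring A, via α-phenylselanyl formyl lactone 16 (not isolated)
Conditions: PhSeCl, pyridine, CH2Cl2, 0 °C; then 30 % H2O2, 0 °C
Reagents that add atoms: none
Why: Selenenylation of the enolised β‑dicarbonyl and oxidation to the selenoxide, whose syn‑elimination can only take a hydrogen from C9, should give the endocyclic C8=C9 alkene activated by both the lactone and the formyl group (selenoxide elimination).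

**Step 10**
Reactants: 18 (1E,3E)-buta-1,3-diene-1,4-diyl diacetate
Product: 20 (1E,3E)-1,4-bis(tert-butyldimethylsilyloxy)buta-1,3-diene, via dilithium dienediolate 19 (not isolated)
Conditions: MeLi (4.1 equiv), DME, −78 → 0 °C; then TBSCl (2.2 equiv), DMPU, −78 °C → rt
Reagents that add atoms: tert-butyl(chloro)dimethylsilane, CC(C)(C)[Si](C)(C)Cl
Why: Cleavage of both enol acetates by methyllithium should give the dienediolate with retention of the two enolate geometries, and O‑silylation fixes them as the (1E,3E)‑bis(silyl enol ether).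

**Step 11**
Reactants: 17 3-formyl-5,6-dihydropyran-2-one; 20 (1E,3E)-1,4-bis(tert-butyldimethylsilyloxy)buta-1,3-diene
Product: 21 Diels–Alder adduct (ring C cyclohexene C12=C13; 8-CHO; 11β- and 14β-OTBS; H9, C15, O11 and O14 all cis)
Conditions: 20 (1.5 equiv), toluene, 4 Å molecular sieves, rt → 60 °C
Reagents that add atoms: none
Why: Normal‑demand Diels–Alder reaction of the doubly activated C8=C9 dienophile with the electron‑rich diene should form C9–C11 and C8–C14; the (E,E) geometry makes O11 and O14 cis, the endo formyl group (the bulky spiro‑lactone ring points exo) places both cis to C15 and H9, and the diene adds to the lactone face anti to the C5 branch, which is screened by the axial C4 methyl group and the C6 silyloxymethyl arm, setting C8 and C9 relative to C10.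

**Step 12**
Reactants: 21 Diels–Alder adduct
Product: 22 C15 propargylic alcohol (C15 epimers)
Conditions: HC≡CMgBr, THF, −78 → −20 °C; aq. NH4Cl
Reagents that add atoms: ethynylmagnesium bromide, C#C[Mg]Br
Why: 1,2‑Addition of the small acetylide Grignard reagent to the neopentyl aldehyde at low temperature should be chemoselective over the lactone; the new carbinol centre C15 is oxidised away in step 14.

**Step 13**
Reactants: 22 C15 propargylic alcohol
Product: 24 tetracyclic allylic alcohol (ring D closed; C16=C17 methylene; 15-OH), via vinylstannane 23 (not isolated)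
Conditions: Bu3SnH (1.5 equiv), AIBN (0.2 equiv), benzene, 80 °C; then PPTS, CH2Cl2, rt
Reagents that add atoms: none
Why: Tin‑hydride alkyne–alkene radical cyclisation: the stannyl radical adds to the terminal alkyne carbon, the C16 vinyl radical closes ring D by 5‑exo‑trig attack on C13 from the only face the axial C8 side chain can reach (which sets C13), the C12 radical is reduced by the stannane, and protodestannylation leaves the exocyclic methylene.

**Step 14**
Reactants: 24 tetracyclic allylic alcohol
Product: 25 15-oxo-16-ene (α-methylene cyclopentanone) with 1α-OTES, 6-OTBDPS, 11β- and 14β-OTBS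
Conditions: Dess–Martin periodinane, CH2Cl2, 0 °C → rt
Reagents that add atoms: none
Why: Dess–Martin oxidation of the only free (allylic) hydroxyl should give the enone, while the silyl ether on O14 prevents retro‑aldol cleavage.

**Step 15**
Reactants: 25 15-oxo-16-ene with 1α-OTES
Product: 27 1α-acetate with 6-OTBDPS and 11β- and 14β-OTBS, via 1-alcohol 26 (not isolated)
Conditions: HF·pyridine, pyridine, THF, 0 °C; then Ac2O, DMAP (cat.), pyridine, CH2Cl2, 0 °C → rt
Reagents that add atoms: acetic anhydride, CC(=O)OC(C)=O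
Why: Buffered HF·pyridine should cleave the secondary triethylsilyl ether much faster than the secondary TBS and primary TBDPS ethers, and the freed equatorial 1‑hydroxyl is acetylated at once (retention at C1) before it can attack the C7 lactone carbonyl.

**Step 16**
Reactants: 27 1α-acetate with 6-OTBDPS and 11β- and 14β-OTBS
Product: 28 target (1α-acetoxy-6,11β,14β-trihydroxy-15-oxo-6,7-seco-ent-kaur-16-en-7,20-olide)
Conditions: HF·pyridine (excess), THF, 0 → 40 °C
Reagents that add atoms: none
Why: Fluoride cleavage of the three remaining silyl ethers under mildly acidic conditions should be tolerated by the acetate, the lactone, the α‑methylene ketone and the β‑hydroxy ketone.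

**Compound list**
1 | (5R)-5-[(1R,2S,5R)-2-isopropyl-5-methylcyclohexyloxy]furan-2(5H)-one | O=C1C=C[C@H](O[C@@H]2C[C@H](C)CC[C@H]2C(C)C)O1 | starting material
2 | trans-3,4-dibromo-5-(l-menthyloxy)dihydrofuran-2(3H)-one (4-Br anti to menthyloxy) | O=C1[C@H](Br)[C@@H](Br)[C@H](O[C@@H]2C[C@H](C)CC[C@H]2C(C)C)O1 | intermediate (not isolated)
3 | (5R)-3-bromo-5-(l-menthyloxy)furan-2(5H)-one | O=C1C(Br)=C[C@H](O[C@@H]2C[C@H](C)CC[C@H]2C(C)C)O1 | intermediate
4 | (3-ethoxy-3-oxopropyl)zinc bromide | CCOC(=O)CC[Zn]Br | starting material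
5 | ethyl 3-[(5R)-5-(l-menthyloxy)-2-oxo-2,5-dihydrofuran-3-yl]propanoate | CCOC(=O)CCC1=C[C@H](O[C@@H]2C[C@H](C)CC[C@H]2C(C)C)OC1=O | intermediate
6 | 4-methylpent-4-enal | C=C(C)CCC=O | starting material
7 | iron lactone enolate of the Giese adduct (drawn as the enolate anion; C5 side chain anti to menthyloxy) | CCOC(=O)CCC1=C([O-])O[C@@H](O[C@@H]2C[C@H](C)CC[C@H]2C(C)C)[C@@H]1C(C)(C)CCC=O | intermediate (not isolated)
8 | ethyl 3-[7-hydroxy-4,4-dimethyl-3-(l-menthyloxy)-1-oxohexahydroisobenzofuran-7a-yl]propanoate, cis-fused, 7-OH (C1) cis to the lactone carbonyl, menthyloxy trans to the gem-dimethyl carbon | O=C1[C@]2([C@@H](O)CCC(C)(C)[C@H]2[C@H](O[C@@H]3C[C@H](C)CC[C@H]3C(C)C)O1)CCC(=O)OCC | intermediate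
9 | 1-O-triethylsilyl ether of 8 | O=C1[C@]2([C@@H](O[Si](CC)(CC)CC)CCC(C)(C)[C@H]2[C@H](O[C@@H]3C[C@H](C)CC[C@H]3C(C)C)O1)CCC(=O)OCC | intermediate
10 | ring A triol: 1α-OTES, CH2OH on C5 (C6), CH2OH (C20) and 3-hydroxypropyl (C9–C8–C7) on C10 | OC[C@]1([C@@H](O[Si](CC)(CC)CC)CCC(C)(C)[C@H]1CO)CCCO | intermediate
11 | spiro lactol (7-hydroxy-7,20-epoxide; C7 epimers), 6-OH, 1α-OTES | OC1OC[C@]2([C@@H](O[Si](CC)(CC)CC)CCC(C)(C)[C@H]2CO)CC1 | intermediate (not isolated)
12 | spiro δ-lactone (7,20-olide), 6-OH, 1α-OTES | O=C1OC[C@]2([C@@H](O[Si](CC)(CC)CC)CCC(C)(C)[C@H]2CO)CC1 | intermediate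
13 | spiro δ-lactone, 6-OTBDPS, 1α-OTES | O=C1OC[C@]2([C@@H](O[Si](CC)(CC)CC)CCC(C)(C)[C@H]2CO[Si](c3ccccc3)(c3ccccc3)C(C)(C)C)CC1 | intermediate
14 | lithium enolate of 13 (C7=C8) | [Li+].[O-]C1OC[C@]2([C@@H](O[Si](CC)(CC)CC)CCC(C)(C)[C@H]2CO[Si](c3ccccc3)(c3ccccc3)C(C)(C)C)CC=1 | intermediate (not isolated)
15 | 8-formyl spiro δ-lactone (drawn as formyl tautomer, C8 epimers) | O=C1OC[C@]2([C@@H](O[Si](CC)(CC)CC)CCC(C)(C)[C@H]2CO[Si](c3ccccc3)(c3ccccc3)C(C)(C)C)CC1C=O | intermediate
16 | 8-formyl-8-(phenylselanyl) spiro δ-lactone (C8 epimers) | O=C1OC[C@]2([C@@H](O[Si](CC)(CC)CC)CCC(C)(C)[C@H]2CO[Si](c3ccccc3)(c3ccccc3)C(C)(C)C)CC1(C=O)[Se]c4ccccc4 | intermediate (not isolated)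
17 | 3-formyl-5,6-dihydro-2H-pyran-2-one (C8=C9, 8-CHO) spiro-fused at C10 to ring A, 6-OTBDPS, 1α-OTES | O=C1OC[C@]2([C@@H](O[Si](CC)(CC)CC)CCC(C)(C)[C@H]2CO[Si](c3ccccc3)(c3ccccc3)C(C)(C)C)C=C1C=O | intermediate
18 | (1E,3E)-buta-1,3-diene-1,4-diyl diacetate | CC(=O)O/C=C/C=C/OC(C)=O | starting material
19 | dilithium (1E,3E)-buta-1,3-diene-1,4-diolate | [Li+].[Li+].[O-]/C=C/C=C/[O-] | intermediate (not isolated)
20 | (1E,3E)-1,4-bis(tert-butyldimethylsilyloxy)buta-1,3-diene | CC(C)(C)[Si](C)(C)O/C=C/C=C/O[Si](C)(C)C(C)(C)C | intermediate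
21 | Diels–Alder adduct: ring C cyclohexene (C12=C13) cis-fused to the δ-lactone, 8-CHO, 11β- and 14β-OTBS (H9, C15, O11, O14 all cis), 6-OTBDPS, 1α-OTES | O=C[C@@]12C(=O)OC[C@]3([C@@H](O[Si](CC)(CC)CC)CCC(C)(C)[C@H]3CO[Si](c4ccccc4)(c4ccccc4)C(C)(C)C)[C@@H]1[C@@H](O[Si](C)(C)C(C)(C)C)C=C[C@H]2O[Si](C)(C)C(C)(C)C | intermediate
22 | C15 propargylic alcohol of 21 (C15 epimers) | C#CC(O)[C@@]12C(=O)OC[C@]3([C@@H](O[Si](CC)(CC)CC)CCC(C)(C)[C@H]3CO[Si](c4ccccc4)(c4ccccc4)C(C)(C)C)[C@@H]1[C@@H](O[Si](C)(C)C(C)(C)C)C=C[C@H]2O[Si](C)(C)C(C)(C)C | intermediate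
23 | cyclised vinylstannane (C17–SnBu3, alkene geometry not defined; 15-OH epimers) | CCCC[Sn](CCCC)(CCCC)C=C1C(O)[C@@]23C(=O)OC[C@]4([C@@H](O[Si](CC)(CC)CC)CCC(C)(C)[C@H]4CO[Si](c5ccccc5)(c5ccccc5)C(C)(C)C)[C@@H]2[C@@H](O[Si](C)(C)C(C)(C)C)C[C@@H]1[C@H]3O[Si](C)(C)C(C)(C)C | intermediate (not isolated)
24 | tetracyclic allylic alcohol: bicyclo[3.2.1]octane rings C/D, C16=C17, 15-OH (epimers), silyl ethers as in 21 | C=C1C(O)[C@@]23C(=O)OC[C@]4([C@@H](O[Si](CC)(CC)CC)CCC(C)(C)[C@H]4CO[Si](c5ccccc5)(c5ccccc5)C(C)(C)C)[C@@H]2[C@@H](O[Si](C)(C)C(C)(C)C)C[C@@H]1[C@H]3O[Si](C)(C)C(C)(C)C | intermediate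
25 | 15-oxo-16-ene, 1α-OTES, 6-OTBDPS, 11β,14β-bis(OTBS) | C=C1C(=O)[C@@]23C(=O)OC[C@]4([C@@H](O[Si](CC)(CC)CC)CCC(C)(C)[C@H]4CO[Si](c5ccccc5)(c5ccccc5)C(C)(C)C)[C@@H]2[C@@H](O[Si](C)(C)C(C)(C)C)C[C@@H]1[C@H]3O[Si](C)(C)C(C)(C)C | intermediate
26 | 1α-alcohol of 25 | C=C1C(=O)[C@@]23C(=O)OC[C@]4([C@@H](O)CCC(C)(C)[C@H]4CO[Si](c5ccccc5)(c5ccccc5)C(C)(C)C)[C@@H]2[C@@H](O[Si](C)(C)C(C)(C)C)C[C@@H]1[C@H]3O[Si](C)(C)C(C)(C)C | intermediate (not isolated)
27 | 1α-acetate, 6-OTBDPS, 11β,14β-bis(OTBS) | C=C1C(=O)[C@@]23C(=O)OC[C@]4([C@@H](OC(C)=O)CCC(C)(C)[C@H]4CO[Si](c5ccccc5)(c5ccccc5)C(C)(C)C)[C@@H]2[C@@H](O[Si](C)(C)C(C)(C)C)C[C@@H]1[C@H]3O[Si](C)(C)C(C)(C)C | intermediate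
28 | 1α-acetoxy-6,11β,14β-trihydroxy-15-oxo-6,7-seco-ent-kaur-16-en-7,20-olide (CNP0225182.1) | C=C1C(=O)[C@@]23C(=O)OC[C@]4([C@@H](OC(C)=O)CCC(C)(C)[C@H]4CO)[C@@H]2[C@@H](O)C[C@@H]1[C@H]3O | target

**Step count and risks**
Total step count: 16. Longest linear sequence: 15 (steps 1–9 and 11–16; step 10 makes the diene).

Steps most likely to fail:

1. Step 3 (proposed new method). The lactone enolate may be protonated or reduced before it closes onto the aldehyde, leaving only the Giese adduct, the aldehyde may be reduced by the iron hydride, or the aldol may lose selectivity at C1. The fallback sets out from 5 and uses a Diels–Alder reaction, which is known for 5‑alkoxybutenolides. Commercial 4‑methylpent‑2‑enal would be converted with TESOTf/Et3N into (1E)‑triethyl[(4‑methylpenta‑1,3‑dien‑1‑yl)oxy]silane F1. Heating F1 with 5 (toluene, 110–140 °C, or 1.2 GPa at 50 °C) should give, by anti‑facial, endo addition with the silyloxy terminus on the α‑carbon, the cyclohexene cycloadduct F2, which already holds C4–C5, C1–C10 and the 1‑OTES group. Hydrogenation of its C2=C3 bond (H2, Pd/C, EtOAc) comes back to the route at 9, so step 4 is then not needed.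

2. Step 11. The formyl enoate may react as a heterodiene (inverse‑demand hetero‑Diels–Alder), the bis(silyl enol ether) may undergo Mukaiyama–Michael addition or desilylation, or facial selectivity at the hindered spiro‑lactone alkene may be poor. The fallback sets out from 17 and introduces the two oxygens by singlet‑oxygen cycloaddition instead. Heating 17 with 2H‑pyran‑2‑one (xylene, 130 °C) should give the bridged lactone cycloadduct F3 (regio‑ and endo/exo isomers converge), which loses CO2 to the cyclohexa‑1,3‑diene F4. Singlet oxygen (O2, hν, tetraphenylporphyrin, CH2Cl2, −78 °C) should add to the diene face anti to C10 to give the endoperoxide F5. Thiourea in MeOH reduces the O–O bond to the cis‑11,14‑diol F6, and TBSOTf/2,6‑lutidine returns to the route at 21.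

3. Step 13. The vinyl radical may be reduced before it cyclises, close 6‑endo, or rearrange (homoallyl–cyclopropylcarbinyl) to the bicyclo[2.2.2]octane, or the alkyne may be hydrostannylated without ring closure. The fallback sets out from 22 and closes ring D by organopalladium chemistry. Bromoboration with B‑bromo‑9‑borabicyclo[3.3.1]nonane followed by AcOH protonolysis should give the 2‑bromoallylic alcohol F7. A reductive Heck cyclisation (Pd(OAc)2, PPh3, HCO2Na, DMF, 80 °C) then proceeds by 5‑exo carbopalladation onto C13; the C12–Pd intermediate has no syn β‑hydrogen and is reduced by formate, which returns to the route at 24.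

**Further compounds**
F1 | step 3 | (1E)-triethyl[(4-methylpenta-1,3-dien-1-yl)oxy]silane | CC(C)=C/C=C/O[Si](CC)(CC)CC
F2 | step 3 | Diels–Alder cycloadduct of 5 and F1 (ring A with C2=C3, 1-OTES, menthyloxy lactone) | O=C1[C@]2([C@@H](O[Si](CC)(CC)CC)C=CC(C)(C)[C@H]2[C@H](O[C@@H]3C[C@H](C)CC[C@H]3C(C)C)O1)CCC(=O)OCC
F3 | step 11 | bridged lactone cycloadduct of 17 and 2H-pyran-2-one (one regioisomer drawn, new bridgeheads not defined) | O=C[C@@]12C(=O)OC[C@]3([C@@H](O[Si](CC)(CC)CC)CCC(C)(C)[C@H]3CO[Si](c4ccccc4)(c4ccccc4)C(C)(C)C)[C@@H]1C5OC(=O)C2C=C5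
F4 | step 11 | ring C cyclohexa-1,3-diene (C11=C12, C13=C14), 8-CHO | O=C[C@@]12C(=O)OC[C@]3([C@@H](O[Si](CC)(CC)CC)CCC(C)(C)[C@H]3CO[Si](c4ccccc4)(c4ccccc4)C(C)(C)C)[C@@H]1C=CC=C2
F5 | step 11 | 11,14-endoperoxide (O–O bridge cis to C15 and H9) | O=C[C@@]12C(=O)OC[C@]3([C@@H](O[Si](CC)(CC)CC)CCC(C)(C)[C@H]3CO[Si](c4ccccc4)(c4ccccc4)C(C)(C)C)[C@@H]1[C@H]5OO[C@@H]2C=C5
F6 | step 11 | cis-11β,14β-diol of the ring C cyclohexene | O=C[C@@]12C(=O)OC[C@]3([C@@H](O[Si](CC)(CC)CC)CCC(C)(C)[C@H]3CO[Si](c4ccccc4)(c4ccccc4)C(C)(C)C)[C@@H]1[C@@H](O)C=C[C@H]2O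
F7 | step 13 | 2-bromoallylic alcohol (C16 bromide, C15 epimers) | C=C(Br)C(O)[C@@]12C(=O)OC[C@]3([C@@H](O[Si](CC)(CC)CC)CCC(C)(C)[C@H]3CO[Si](c4ccccc4)(c4ccccc4)C(C)(C)C)[C@@H]1[C@@H](O[Si](C)(C)C(C)(C)C)C=C[C@H]2O[Si](C)(C)C(C)(C)C
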